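**Structural features**

The target is an isoflavan. A chroman (benzo ring A fused through C4a and C8a to the dihydropyran ring C) carries at C3 a 2,3-dimethoxy-1,4-benzoquinone (ring B), bonded through quinone carbon 5. Ring A has four oxygens in a row: the ring oxygen O1 on C8a, methoxy groups on C8 and C6, and a free hydroxyl on C7; only C5 bears hydrogen. C3 is the only stereocentre and is (S), so there is no relative configuration to control, only the absolute one. The fragile parts are the quinone (a Michael acceptor with two vinylogous-ester methoxy groups, which also makes H–C3 vinylogously acidic) and the electron-rich ring A phenol, which is a reductant sitting in the same molecule as an oxidant. The real difficulty is to place four different oxygen functions on ring A in the right order, to keep O7 distinct from the two methoxy oxygens, and to hold back the quinone oxidation level of ring B until the end. The feature used is this: once the O1–C8a bond is removed, ring A is a 4-oxy-3,5-dimethoxyphenyl (syringyl) group attached through C4a, and its two ortho carbons (C8a and C5) are mirror images of each other. Closing O1 onto either of them therefore gives the same chroman.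

**Logic of the disconnections**

17 to 15 by way of 16. No skeletal bond is cut. The two quinone carbonyls are traced to the hydroxyls of 16, and these to the ester oxygens of 15. The quinone is the least robust group and acidifies H–C3, so it should appear in the last operation; every earlier compound then carries ring B as an electron-poor arene. The forward step must cleave two hindered aryl esters without base and oxidise the hydroquinone without touching the ring A hydroxyl.

15 to 14. The O7–CH2Ph bond is cut. During ring closure O7 has to be an ether (a donor without O–H) and has to stay distinguishable from the oxygens on C6 and C8. The forward step is a hydrogenolysis that must leave the aryl esters alone.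

14 to 13. The O1–C8a bond is cut; this is the strategic disconnection. It removes ring C and gives ring A a mirror plane through C4a and C7, so 13 contains no ring A regiochemistry. The forward step must oxidise ring A in preference to ring B, direct the hydroxyl to an ortho carbon and not to C4a, and leave H–C3 alone.

13 to 11 by way of 12. C2 is traced from CH2OH to a carboxyl group, then hydrogen is removed from C3 and C4 to give the C3=C4 double bond. An α-aryl cinnamic acid is a substrate class in which a carboxylate-directed hydrogenation can set such a centre catalytically. The demands are face selectivity on a crowded trisubstituted alkene with a catalyst that spares the benzyl ether, and an acid reduction that spares the esters.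

11 to 8 and 10. The C3=C4 bond is cut to an aryl acetic acid and an aromatic aldehyde, two pieces of similar size with one ring each. The forward condensation must give the geometry with the two aryl groups cis and must not disturb the ester ortho to the reacting CH2.

10 to 9. The benzyl–O bond is cut. This leads to a commercial phenolic aldehyde with the substitution pattern of ring A minus O1.

8 to 6 by way of 7. The carboxyl carbon is traced to the internal carbon of an allyl group whose C=C bond is cleaved. The acid side chain is thereby reduced to a group that a sigmatropic shift can deliver to a defined ring position. The forward step must cleave the alkene without attacking the arene and without isolating the aldehyde.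

6 to 4 by way of 5. The two acyl–O bonds are cut and the hydroquinone is taken back to the quinone, so that the para oxygen can come from oxidation of a phenol. The hydroquinone must be acylated before air reaches it.

4 to 3. The C–O bond para to the phenolic oxygen is cut. A phenol with both ortho positions occupied and the para position free is the best substrate for oxygenation to a para-quinone.

3 to 1 by way of 2. The aryl–CH2 bond is cut and the allyl group returned to the phenolic oxygen. One ortho position of 1 is blocked by methoxy, so the rearrangement has only one place to deliver the allyl group.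

**Other disconnections considered**

Alternative 1: The cut goes through ring C at two bonds, C3–C4 and O1–C2. In the forward sense fluoride desilylates the benzylic bromide A1, which loses bromide to give the ortho-quinone methide A2. A chiral isothiourea, acylated by the aryl ester A3, forms an ammonium enolate that adds to the exocyclic methylene of A2; the phenoxide then closes the lactone and releases the catalyst, giving A4 with C3 set by the catalyst.
- In its favour: two bonds, ring C and the stereocentre are made in one convergent catalytic operation, and the reaction type is established for simpler partners. On mechanistic precedent it is the better plan.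
- Also in its favour: ring B can stay as a bis(benzyl ether) because no oxidation follows, so all three benzyl groups fall in one hydrogenolysis. On protecting-group economy at the end it is at least the equal.
- Against it: the C8a oxygen must be on ring A beforehand. A1 is therefore a pentasubstituted benzene with four contiguous, differentiated oxygens and no symmetry to help its preparation, whereas the chosen plan takes ring A from a symmetric aldehyde.
- Against it: C3 of A4 is benzylic and α to a lactone carbonyl, so it could epimerise under the fluoride and aryloxide present.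
- Against it: the lactone carbonyl must still be taken down to CH2 (hydride reduction, then Mitsunobu ring closure), two operations the chosen plan does not need.
- Overall: more secure bond formation, less secure configuration, a longer way to the ring A partner, and about the same total length.

Alternative 2: The cut is the C5–C6 bond, so ring A is built and not bought. On heating, the cyclobutenone A5 should open to a dienylketene; a six-electron ring closure joins the ketene carbon to the alkene terminus and tautomerisation gives the hydroquinone A6.
- In its favour: a thermal pericyclic cascade under neutral conditions with good precedent, on which point it is better than the chosen key step.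
- Also in its favour: all ring A oxygens are placed by construction, and C3 is remote from the reacting atoms. On stereochemical safety it is the equal of the chosen plan.
- Against it: A6 has two free hydroxyls (on C6 and C8a) that must be told apart, one to be methylated and the other closed onto C2. It also carries a tert-butyl ether that must be removed later, and it is an air-sensitive hydroquinone that would oxidise to a ring A quinone.
- Against it: A5 needs a mixed tert-butyl methyl squarate and addition of the alkenyllithium to the right one of two similar carbonyls, and the stereocentre has to be made beforehand in the alkenyl fragment.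
- Overall: it forms more of the skeleton in its key step and rests on safer mechanism, but it is clearly longer (squarate and fragment preparation, then methylation, desilylation, ring closure, two kinds of deprotection and oxidation).

Alternative 3: The cuts are C2–C3 and C3–C4. C3, carrying ring B, is inserted as one carbon into the furan double bond of the benzofuran A7. The chlorodiazirine A8 should lose dinitrogen to a chlorocarbene that cyclopropanates that bond; the chlorocyclopropane opens with loss of chloride to the aromatic benzopyrylium salt A9.
- In its favour: it is the most convergent of the four plans, makes two C–C bonds at once, is driven by aromatisation, and brings ring B in late. On convergence it is better than the chosen plan.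
- Against it: A9 is planar, so C3 is not set. A separate enantioselective reduction is needed; that is feasible by asymmetric hydrogenation of the derived isoflavene but costs a step and a second catalyst.
- Against it: A7 already contains O1 and the full contiguous oxygen pattern, so it meets the same regiochemical problem as alternative 1.
- Against it: A8 is an electron-rich aryl chlorodiazirine. Its preparation by hypochlorite oxidation of an amidine competes with ring chlorination and its handling is a safety concern. The donor-substituted carbene is a weak electrophile that could also attack the benzo ring or the benzyl ethers, and A9 adds water readily.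
- Overall: carbon insertion of this kind is established for indoles and pyrroles more than for benzofurans, so on precedent it is only the equal of the chosen plan. It could be the shorter route from its fragments, but the fragments themselves are longer to make.

Key step: step 10

Assumption: C3 is read as (S) from the target SMILES (priorities C2 > ring B carbon > C4 > H), chroman numbering is used for the same atoms in open-chain intermediates, and the enantiomer of the hydrogenation ligand in step 8 is to be chosen to match this configuration.

Step 1
Reactants: 1 2,3-dimethoxyphenol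
Product: 2 1-(allyloxy)-2,3-dimethoxybenzene
Conditions: allyl bromide, K2CO3, acetone, reflux
Reagents that add atoms: allyl bromide, C=CCBr
Why: Williamson ether synthesis; the phenoxide is alkylated on oxygen by the allylic bromide in an SN2 reaction and nothing else in the molecule is nucleophilic.

Step 2
Reactants: 2 1-(allyloxy)-2,3-dimethoxybenzene
Product: 3 6-allyl-2,3-dimethoxyphenol
Conditions: N,N-diethylaniline, 195 °C
Reagents that add atoms: none
Why: Aromatic Claisen rearrangement ([3,3]-sigmatropic shift followed by tautomerisation); one ortho position is blocked by methoxy, so the allyl group should arrive only at C6, the carbon that later carries the acetic acid chain.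

Step 3
Reactants: 3 6-allyl-2,3-dimethoxyphenol
Product: 4 5-allyl-2,3-dimethoxy-1,4-benzoquinone
Conditions: Co(salen) [C16H14CoN2O2] (5 mol%), O2 (1 atm), DMF, 25 °C
Reagents that add atoms: dioxygen, O=O
Why: Cobalt–salen-catalysed aerobic oxidation of a phenol to the para-quinone through the phenoxyl radical; both ortho positions are substituted and the para position is free, so oxygen should enter para and radical coupling is disfavoured.

Step 4
Reactants: 4 5-allyl-2,3-dimethoxy-1,4-benzoquinone
Product: 6 5-allyl-2,3-dimethoxy-1,4-phenylene bis(2,2-dimethylpropanoate), via 5-allyl-2,3-dimethoxyhydroquinone 5 (not isolated)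
Conditions: Na2S2O4, EtOAc/H2O, 25 °C; organic phase dried under Ar; then t-BuCOCl, Et3N, DMAP (cat.), CH2Cl2, 0 → 25 °C
Reagents that add atoms: pivaloyl chloride, CC(C)(C)C(Cl)=O
Why: Dithionite reduction of the quinone followed by DMAP-catalysed O-acylation; the hydroquinone is acylated without isolation because it reoxidises in air, and pivalates are chosen because they withstand the later amine, hydride-free and hydrogenation steps and make ring B electron-poor.

Step 5
Reactants: 6 5-allyl-2,3-dimethoxy-1,4-phenylene bis(2,2-dimethylpropanoate)
Product: 8 [3,4-dimethoxy-2,5-bis(pivaloyloxy)phenyl]acetic acid, via arylacetaldehyde 7 (not isolated)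
Conditions: O3, MeCN/H2O (9:1), 0 °C; N2 purge; then NaClO2, NaH2PO4, 0 → 25 °C
Reagents that add atoms: ozone, [O-][O+]=O; sodium chlorite, [Na+].[O-]Cl=O
Why: Ozonolysis in wet solvent, where water intercepts the carbonyl oxide so that the aldehyde forms without a reductive work-up, then Pinnick (chlorite) oxidation in the same flask with the hydrogen peroxide from the first stage as hypochlorite scavenger; the terminal alkene should react with ozone far faster than the acylated arene, and the enolisable arylacetaldehyde is never handled.

Step 6
Reactants: 9 syringaldehyde (4-hydroxy-3,5-dimethoxybenzaldehyde)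
Product: 10 4-(benzyloxy)-3,5-dimethoxybenzaldehyde
Conditions: BnBr, K2CO3, DMF, 60 °C
Reagents that add atoms: benzyl bromide, BrCc1ccccc1
Why: Williamson ether synthesis on the hindered but acidic phenol; the benzyl group keeps O7 an ether donor through the key step and distinct from the two methoxy groups.

Step 7
Reactants: 8 [3,4-dimethoxy-2,5-bis(pivaloyloxy)phenyl]acetic acid; 10 4-(benzyloxy)-3,5-dimethoxybenzaldehyde
Product: 11 (E)-3-[4-(benzyloxy)-3,5-dimethoxyphenyl]-2-[3,4-dimethoxy-2,5-bis(pivaloyloxy)phenyl]prop-2-enoic acid
Conditions: Ac2O, Et3N, 110 °C; then H2O, 80 °C; aq. HCl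
Reagents that add atoms: none
Why: Perkin condensation: the mixed anhydride of 8 is enolised by the amine, adds to the non-enolisable aldehyde and eliminates after O-acetylation; the acid with the two aryl groups cis (E) is the usual outcome and the mixed anhydride is hydrolysed on work-up.

Step 8
Reactants: 11 (E)-3-[4-(benzyloxy)-3,5-dimethoxyphenyl]-2-[3,4-dimethoxy-2,5-bis(pivaloyloxy)phenyl]prop-2-enoic acid
Product: 12 (2S)-3-[4-(benzyloxy)-3,5-dimethoxyphenyl]-2-[3,4-dimethoxy-2,5-bis(pivaloyloxy)phenyl]propanoic acid
Conditions: [Ir(cod)(L)][B(C6H3(CF3)2)4] (1 mol%; L = chiral 7-(diarylphosphino)-7'-(oxazolin-2-yl)-1,1'-spirobiindane; made from [Ir(cod)Cl]2, L and Na[B(C6H3(CF3)2)4]), H2 (6 atm), Et3N (0.5 equiv), MeOH, 40 °C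
Reagents that add atoms: none
Why: Carboxylate-directed, iridium-catalysed asymmetric hydrogenation of an α-aryl cinnamic acid; the carboxylate binds the cationic metal and the spiro phosphine–oxazoline ligand differentiates the alkene faces, so C3 is set here as (S) by the choice of ligand enantiomer. A homogeneous iridium catalyst should leave the benzyl ether and the aryl esters untouched.

Step 9
Reactants: 12 (2S)-3-[4-(benzyloxy)-3,5-dimethoxyphenyl]-2-[3,4-dimethoxy-2,5-bis(pivaloyloxy)phenyl]propanoic acid
Product: 13 (2S)-3-[4-(benzyloxy)-3,5-dimethoxyphenyl]-2-[3,4-dimethoxy-2,5-bis(pivaloyloxy)phenyl]propan-1-ol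
Conditions: BH3·SMe2, THF, 0 → 25 °C; then MeOH, H2O
Reagents that add atoms: none
Why: Chemoselective borane reduction of a carboxylic acid through its acyloxyborane, which is much faster than reduction of esters; the medium is neutral, so the α-aryl stereocentre and the pivalates should be unaffected.

Step 10
Reactants: 13 (2S)-3-[4-(benzyloxy)-3,5-dimethoxyphenyl]-2-[3,4-dimethoxy-2,5-bis(pivaloyloxy)phenyl]propan-1-ol
Product: 14 (3S)-7-(benzyloxy)-3-[3,4-dimethoxy-2,5-bis(pivaloyloxy)phenyl]-6,8-dimethoxychroman
Conditions: 9-mesityl-10-methylacridinium tetrafluoroborate (5 mol%), Co(dmgH)2(py)Cl (5 mol%), degassed MeCN (0.02 M), no added base, 450 nm LEDs, Ar, 25 °C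
Reagents that add atoms: none
Why: Proposed new method: the excited acridinium salt, a one-electron oxidant strong enough for alkoxyarenes, should take an electron from the trialkoxy ring A; the tethered hydroxyl should add to the radical cation at C8a and lose its proton, and the cyclohexadienyl radical should then give a hydrogen atom to the cobaloxime in its divalent state (formed when the acridinyl radical reduces the trivalent cobalt complex, which also returns the photocatalyst), the cobalt hydride and the proton leaving as H2. The closest known reaction types are acridinium-photoredox C–H amination of alkoxyarenes, acridinium/cobaloxime dehydrogenative lactonisation of biaryl carboxylic acids and the chemical-oxidant cyclisation of 3-arylpropan-1-ols to chromans, all through arene radical cations; what is new is a hydrogen-evolving C–O closure by a plain primary alcohol onto a syringyl ring. The one ring that closes is the six-membered ring C, by attack of O1 on the ortho carbon; counted against the C4a–C8a bond this is a 6-endo closure and counted against C8–C8a a 6-exo closure, and either is geometrically easy on a delocalised radical cation. No stereocentre is formed, and C3 should keep its configuration because it takes no part and no base is present to deprotonate a benzylic position of the radical cation. Three selectivities are needed: ring A over ring B, which the two pivalates should secure by raising the oxidation potential of ring B (a hole formed there should pass to ring A, the only ring with a nucleophile in reach); ortho over ipso attack, expected because the C7 benzyloxy group is pushed out of the ring plane by its two neighbours, so the charge is carried by the in-plane methoxy groups and appears para to them at C8a and C5, and because addition at C4a is reversible while ortho addition ends in rearomatisation; and one ortho carbon over the other, a choice the mirror symmetry of the syringyl ring removes. Hydrogen evolution is preferred to an oxygen-based terminal oxidant because 14, a tetraalkoxyarene, is more easily oxidised than 13; the reaction should be stopped short of full conversion and 13 recycled.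

Step 11
Reactants: 14 (3S)-7-(benzyloxy)-3-[3,4-dimethoxy-2,5-bis(pivaloyloxy)phenyl]-6,8-dimethoxychroman
Product: 15 (3S)-3-[3,4-dimethoxy-2,5-bis(pivaloyloxy)phenyl]-6,8-dimethoxychroman-7-ol
Conditions: H2 (1 atm), Pd/C (10%), EtOAc, 25 °C
Reagents that add atoms: none
Why: Hydrogenolysis of a benzyl aryl ether on palladium; the aryl pivalates, the methyl ethers and the non-benzylic O1–C2 bond of the chroman should be inert.

Step 12
Reactants: 15 (3S)-3-[3,4-dimethoxy-2,5-bis(pivaloyloxy)phenyl]-6,8-dimethoxychroman-7-ol
Product: 17 5-[(3S)-7-hydroxy-6,8-dimethoxychroman-3-yl]-2,3-dimethoxy-1,4-benzoquinone, via hydroquinone 16 (not isolated)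
Conditions: i-Bu2AlH (6 equiv), CH2Cl2, −78 → 0 °C, Ar; aq. tartaric acid; then Ag2O (1.2 equiv), MgSO4, Et2O, 0 °C
Reagents that add atoms: none
Why: Reductive cleavage of the hindered aryl esters by an aluminium hydride (no alkoxide base), then two-electron oxidation of the hydroquinone with silver oxide in neutral ether; the hydroquinone is much more easily oxidised than the ring A phenol. The quinone is unveiled last because it would not survive the earlier base and hydride steps and would make H–C3 labile.

**Compound list**

1 | 2,3-dimethoxyphenol | COc1cccc(O)c1OC | starting material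
2 | 1-(allyloxy)-2,3-dimethoxybenzene | C=CCOc1cccc(OC)c1OC | intermediate
3 | 6-allyl-2,3-dimethoxyphenol | C=CCc1ccc(OC)c(OC)c1O | intermediate
4 | 5-allyl-2,3-dimethoxy-1,4-benzoquinone | C=CCC1=CC(=O)C(OC)=C(OC)C1=O | intermediate
5 | 5-allyl-2,3-dimethoxybenzene-1,4-diol (formed in the flask, not isolated) | C=CCc1cc(O)c(OC)c(OC)c1O | intermediate
6 | 5-allyl-2,3-dimethoxy-1,4-phenylene bis(2,2-dimethylpropanoate) | C=CCc1cc(OC(=O)C(C)(C)C)c(OC)c(OC)c1OC(=O)C(C)(C)C | intermediate
7 | [3,4-dimethoxy-2,5-bis(pivaloyloxy)phenyl]acetaldehyde (formed in the flask, not isolated) | O=CCc1cc(OC(=O)C(C)(C)C)c(OC)c(OC)c1OC(=O)C(C)(C)C | intermediate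
8 | [3,4-dimethoxy-2,5-bis(pivaloyloxy)phenyl]acetic acid | OC(=O)Cc1cc(OC(=O)C(C)(C)C)c(OC)c(OC)c1OC(=O)C(C)(C)C | intermediate
9 | syringaldehyde (4-hydroxy-3,5-dimethoxybenzaldehyde) | COc1cc(C=O)cc(OC)c1O | starting material
10 | 4-(benzyloxy)-3,5-dimethoxybenzaldehyde | COc1cc(C=O)cc(OC)c1OCc1ccccc1 | intermediate
11 | (E)-3-[4-(benzyloxy)-3,5-dimethoxyphenyl]-2-[3,4-dimethoxy-2,5-bis(pivaloyloxy)phenyl]prop-2-enoic acid (aryl groups cis) | OC(=O)/C(=C/c1cc(OC)c(OCc2ccccc2)c(OC)c1)c1cc(OC(=O)C(C)(C)C)c(OC)c(OC)c1OC(=O)C(C)(C)C | intermediate
12 | (2S)-3-[4-(benzyloxy)-3,5-dimethoxyphenyl]-2-[3,4-dimethoxy-2,5-bis(pivaloyloxy)phenyl]propanoic acid | COc1c(OC)c(OC(=O)C(C)(C)C)c(cc1OC(=O)C(C)(C)C)[C@H](Cc1cc(OC)c(OCc2ccccc2)c(OC)c1)C(O)=O | intermediate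
13 | (2S)-3-[4-(benzyloxy)-3,5-dimethoxyphenyl]-2-[3,4-dimethoxy-2,5-bis(pivaloyloxy)phenyl]propan-1-ol | COc1c(OC)c(OC(=O)C(C)(C)C)c(cc1OC(=O)C(C)(C)C)[C@H](Cc2cc(OC)c(OCc3ccccc3)c(OC)c2)CO | intermediate
14 | (3S)-7-(benzyloxy)-3-[3,4-dimethoxy-2,5-bis(pivaloyloxy)phenyl]-6,8-dimethoxychroman | COc1c(OC)c(OC(=O)C(C)(C)C)c(cc1OC(=O)C(C)(C)C)[C@H]2COc3c(cc(OC)c(OCc4ccccc4)c3OC)C2 | intermediate
15 | (3S)-3-[3,4-dimethoxy-2,5-bis(pivaloyloxy)phenyl]-6,8-dimethoxychroman-7-ol | COc1c(OC)c(OC(=O)C(C)(C)C)c(cc1OC(=O)C(C)(C)C)[C@H]2COc3c(cc(OC)c(O)c3OC)C2 | intermediate
16 | 5-[(3S)-7-hydroxy-6,8-dimethoxychroman-3-yl]-2,3-dimethoxybenzene-1,4-diol (formed in the flask, not isolated) | COc1c(OC)c(O)c(cc1O)[C@H]2COc3c(cc(OC)c(O)c3OC)C2 | intermediate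
17 | 5-[(3S)-7-hydroxy-6,8-dimethoxychroman-3-yl]-2,3-dimethoxy-1,4-benzoquinone | COC1=C(OC)C(=O)C([C@H]2COc3c(cc(OC)c(O)c3OC)C2)=CC1=O | target

**Step count and least certain steps**

Total: 12 steps. Longest linear sequence: 11 steps (steps 1 to 5 and 7 to 12, from 2,3-dimethoxyphenol); the syringaldehyde branch joins at step 7.

Step 10 (key step, new method). Several processes could defeat it: back electron transfer that outruns ring closure; attack of the hydroxyl at C4a (spiro closure) followed by loss of the O7 substituent; dehydrogenation across C3–C4 after benzylic deprotonation of the radical cation, which would erase the stereocentre; and quenching of the photocatalyst by the more electron-rich product, so that conversion stalls or the product degrades. The fallback uses known chemistry and sets out from 13. Bromination with N-bromosuccinimide (MeCN, 0 °C) should enter only ring A, at one of its two equivalent free positions, to give (2S)-3-[4-(benzyloxy)-2-bromo-3,5-dimethoxyphenyl]-2-[3,4-dimethoxy-2,5-bis(pivaloyloxy)phenyl]propan-1-ol F1. Intramolecular palladium-catalysed aryl ether formation (Pd(OAc)2, 2-(di-tert-butylphosphino)-1,1'-binaphthyl, K3PO4, toluene, 80 °C; zerovalent palladium inserts into C–Br and C–O reductive elimination closes ring C) then comes back to the route at 14. A weak heterogeneous base is specified because a free alkoxide could take the neighbouring pivaloyl group.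

Step 8. Hydrogen delivery could be slow or poorly face-selective because the ortho pivaloyloxy group twists ring B out of the alkene plane and crowds the metal. The fallback sets out from 11: hydrogenation with the achiral complex [Ir(cod)(PCy3)(py)]PF6 (H2, CH2Cl2), which spares the benzyl ether, should give racemic 3-[4-(benzyloxy)-3,5-dimethoxyphenyl]-2-[3,4-dimethoxy-2,5-bis(pivaloyloxy)phenyl]propanoic acid F2. Its enantiomers are then separated by preparative chromatography on a chiral stationary phase, and the (S) acid comes back to the route at 12. The configuration then rests on resolution, at the cost of half the material.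

Step 7. The hindered acid could enolise and condense sluggishly, the product could decarboxylate to a stilbene at the temperature needed, and the pivalate ortho to the reacting CH2 could be exchanged or attacked by the enolate. The fallback sets out from 8 and 10, makes the C3–C4 bond by alkylation and sets C3 with an auxiliary, so it bypasses steps 7 to 9.
- 10 is reduced (NaBH4, MeOH) to [4-(benzyloxy)-3,5-dimethoxyphenyl]methanol F3 and converted (PBr3, CH2Cl2, 0 °C) into 2-(benzyloxy)-5-(bromomethyl)-1,3-dimethoxybenzene F4.
- 8 is joined to (S)-4-benzyl-1,3-oxazolidin-2-one through its mixed pivalic anhydride (t-BuCOCl, Et3N, LiCl, THF) to give (4S)-4-benzyl-3-{[3,4-dimethoxy-2,5-bis(pivaloyloxy)phenyl]acetyl}-1,3-oxazolidin-2-one F5.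
- The sodium enolate (NaN(SiMe3)2, THF, −78 °C) is alkylated by F4 on the face away from the auxiliary benzyl group (Evans alkylation) to give (4S)-4-benzyl-3-{(2S)-3-[4-(benzyloxy)-3,5-dimethoxyphenyl]-2-[3,4-dimethoxy-2,5-bis(pivaloyloxy)phenyl]propanoyl}-1,3-oxazolidin-2-one F6.
- LiBH4 (Et2O, H2O (1 equiv), 0 °C) removes the auxiliary reductively and comes back to the route at 13.

Step 12. Silver oxide could over-oxidise the ring A phenol, a 4-alkyl-2,6-dimethoxyphenol that can go on to a quinone methide, and the quinone could degrade if the work-up turns basic. The fallback sets out from 14 and reverses the order of events. i-Bu2AlH as in step 12 should give 5-[(3S)-7-(benzyloxy)-6,8-dimethoxychroman-3-yl]-2,3-dimethoxybenzene-1,4-diol F7, which is oxidised without isolation by Ag2O to 5-[(3S)-7-(benzyloxy)-6,8-dimethoxychroman-3-yl]-2,3-dimethoxy-1,4-benzoquinone F8; no free phenol is present at that point. Hydrogenolysis (H2, Pd/C, EtOAc) then removes the benzyl group and reduces the quinone, which leads back to 16. Stirring the filtered solution in air, an oxidant too weak for the ring A phenol, should give 17.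

Step 3. The phenoxyl radical could couple, or oxidation could go to an ortho-quinone or to the allyl group. The fallback sets out from 1. Teuber oxidation with K2[ON(SO3)2] (KH2PO4 buffer, acetone/H2O) should give 2,3-dimethoxy-1,4-benzoquinone F9. Addition of allyltributylstannane promoted by BF3·OEt2 (CH2Cl2, −78 °C) at a free ring carbon should then give, after tautomerisation, the allylhydroquinone directly. The fallback comes back to the route at 5, which is acylated as in the second stage of step 4 to give 6.

**Further compounds**

F1 | step 10 | (2S)-3-[4-(benzyloxy)-2-bromo-3,5-dimethoxyphenyl]-2-[3,4-dimethoxy-2,5-bis(pivaloyloxy)phenyl]propan-1-ol | COc1c(OC)c(OC(=O)C(C)(C)C)c(cc1OC(=O)C(C)(C)C)[C@H](Cc2cc(OC)c(OCc3ccccc3)c(OC)c2Br)CO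
F2 | step 8 | racemic 3-[4-(benzyloxy)-3,5-dimethoxyphenyl]-2-[3,4-dimethoxy-2,5-bis(pivaloyloxy)phenyl]propanoic acid | COc1c(OC)c(OC(=O)C(C)(C)C)c(cc1OC(=O)C(C)(C)C)C(Cc1cc(OC)c(OCc2ccccc2)c(OC)c1)C(O)=O
F3 | step 7 | [4-(benzyloxy)-3,5-dimethoxyphenyl]methanol | COc1cc(CO)cc(OC)c1OCc1ccccc1
F4 | step 7 | 2-(benzyloxy)-5-(bromomethyl)-1,3-dimethoxybenzene | COc1cc(CBr)cc(OC)c1OCc1ccccc1
F5 | step 7 | (4S)-4-benzyl-3-{[3,4-dimethoxy-2,5-bis(pivaloyloxy)phenyl]acetyl}-1,3-oxazolidin-2-one | O=C1OC[C@H](Cc2ccccc2)N1C(=O)Cc1cc(OC(=O)C(C)(C)C)c(OC)c(OC)c1OC(=O)C(C)(C)C
F6 | step 7 | (4S)-4-benzyl-3-{(2S)-3-[4-(benzyloxy)-3,5-dimethoxyphenyl]-2-[3,4-dimethoxy-2,5-bis(pivaloyloxy)phenyl]propanoyl}-1,3-oxazolidin-2-one | O=C1OC[C@H](Cc2ccccc2)N1C(=O)[C@@H](Cc1cc(OC)c(OCc2ccccc2)c(OC)c1)c1cc(OC(=O)C(C)(C)C)c(OC)c(OC)c1OC(=O)C(C)(C)C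
F7 | step 12 | 5-[(3S)-7-(benzyloxy)-6,8-dimethoxychroman-3-yl]-2,3-dimethoxybenzene-1,4-diol | COc1c(OC)c(O)c(cc1O)[C@H]2COc3c(cc(OC)c(OCc4ccccc4)c3OC)C2
F8 | step 12 | 5-[(3S)-7-(benzyloxy)-6,8-dimethoxychroman-3-yl]-2,3-dimethoxy-1,4-benzoquinone | COC1=C(OC)C(=O)C([C@H]2COc3c(cc(OC)c(OCc4ccccc4)c3OC)C2)=CC1=O
F9 | step 3 | 2,3-dimethoxy-1,4-benzoquinone | COC1=C(OC)C(=O)C=CC1=O
A1 | alternative 1 | [3-(benzyloxy)-6-(bromomethyl)-2,4-dimethoxyphenoxy](tert-butyl)dimethylsilane | COc1cc(CBr)c(O[Si](C)(C)C(C)(C)C)c(OC)c1OCc1ccccc1
A2 | alternative 1 | 3-(benzyloxy)-2,4-dimethoxy-6-methylidenecyclohexa-2,4-dien-1-one | C=C1C=C(OC)C(OCc2ccccc2)=C(OC)C1=O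
A3 | alternative 1 | 4-nitrophenyl [2,5-bis(benzyloxy)-3,4-dimethoxyphenyl]acetate | O=C(Cc1cc(OCc2ccccc2)c(OC)c(OC)c1OCc1ccccc1)Oc1ccc(cc1)[N+](=O)[O-]
A4 | alternative 1 | (3S)-3-[2,5-bis(benzyloxy)-3,4-dimethoxyphenyl]-7-(benzyloxy)-6,8-dimethoxychroman-2-one | COc1c(OC)c(OCc2ccccc2)c(cc1OCc3ccccc3)[C@H]4C(=O)Oc5c(cc(OC)c(OCc6ccccc6)c5OC)C4
A5 | alternative 2 | 2-(tert-butoxy)-4-{(4S)-4-[2,5-bis(benzyloxy)-3,4-dimethoxyphenyl]-5-[(tert-butyldimethylsilyl)oxy]pent-1-en-2-yl}-4-hydroxy-3-methoxycyclobut-2-en-1-one (carbinol carbon of either configuration) | O=C1C(OC(C)(C)C)=C(OC)C1(O)C(=C)C[C@H](CO[Si](C)(C)C(C)(C)C)c1cc(OCc2ccccc2)c(OC)c(OC)c1OCc1ccccc1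
A6 | alternative 2 | 5-{(2S)-2-[2,5-bis(benzyloxy)-3,4-dimethoxyphenyl]-3-[(tert-butyldimethylsilyl)oxy]propyl}-2-(tert-butoxy)-3-methoxybenzene-1,4-diol | COc1c(OC)c(OCc2ccccc2)c(cc1OCc3ccccc3)[C@H](Cc4cc(O)c(OC(C)(C)C)c(OC)c4O)CO[Si](C)(C)C(C)(C)C
A7 | alternative 3 | 6-(benzyloxy)-5,7-dimethoxy-1-benzofuran | COc1cc2ccoc2c(OC)c1OCc1ccccc1
A8 | alternative 3 | 3-[2,5-bis(benzyloxy)-3,4-dimethoxyphenyl]-3-chloro-3H-diazirine | ClC1(N=N1)c1cc(OCc2ccccc2)c(OC)c(OC)c1OCc1ccccc1
A9 | alternative 3 | 3-[2,5-bis(benzyloxy)-3,4-dimethoxyphenyl]-7-(benzyloxy)-6,8-dimethoxychromenylium chloride | COc1cc2cc(c[o+]c2c(OC)c1OCc3ccccc3)-c4cc(OCc5ccccc5)c(OC)c(OC)c4OCc6ccccc6.[Cl-]
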